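## Retrosynthetic overview

- Ring labels: upper unit rings A/B/C, middle unit rings D/E/F, lower unit rings G/H/I (A, D, G benzo rings; C, F, I pyran rings; B, E, H pendant aryl rings). The target comes from global hydrogenolysis of tetradeca-O-benzyl ether 23, whose ring F 3-OH comes from a C3–Si bond (oxidation with retention).
- Key disconnection: ring F is opened across O1–C2 and C3–C4 to an o-quinone methide of ring D (O1=C8a–C4a=C4, with C4 carrying ring G) and a (Z)-β-silylstyrene carrying ring E. An endo oxa-[4+2] cycloaddition sets C2, C3 and C4 all-cis in one step.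
- Enabling feature: O1 of ring F is a phenolic oxygen on C8a of ring D, and the ortho carbon C4a carries C4, a diarylmethine flanked by rings D and G. This o-hydroxybenzhydryl unit is a latent o-quinone methide, and the all-cis C2/C3/C4 triad of ring F is exactly the endo/(Z)-alkene pattern.
- Benzhydrol 20 comes from the 8-lithio epicatechin ether (rings G/H/I) and salicylaldehyde 11. Ring D of 11 is grown from cyclohexane-1,3-dione, C-alkylated by the C4 cation of ring C (4β, trans to 3-OH), then O-benzylated, formylated and aromatised.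
- The upper unit comes from (+)-dihydrorobinetin (C4 oxygen kept as the leaving group, C3 inverted by oxidation/LiBH(s-Bu)3). Order of ring formation: rings A–C and G–I from the chiral pool, ring D by aromatisation, ring F last.

Key step: step 15

Assumption: compounds 1, 7, 12 and 16 are taken as purchasable; α/β refer to the usual flavan drawing (2R aryl = α); Bn = benzyl.

## Route

Step 1
Reactants: 1 (+)-dihydrorobinetin, (2R,3R)-3,7-dihydroxy-2-(3,4,5-trihydroxyphenyl)chroman-4-one
Product: 2 (2R,3R)-7-(benzyloxy)-3-hydroxy-2-[3,4,5-tris(benzyloxy)phenyl]chroman-4-one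
Conditions: BnBr (4.4 equiv), K2CO3, DMF, N2, rt
Reagents that add atoms: benzyl bromide, BrCc1ccccc1
Why: Williamson etherification in which K2CO3 ionises only the four phenols, so the secondary 3-OH stays free and the 2,3-trans stereocentres are untouched at room temperature under nitrogen.

Step 2
Reactants: 2
Product: 4 (2R,3S,4R)-7-(benzyloxy)-4-(2-ethoxyethoxy)-2-[3,4,5-tris(benzyloxy)phenyl]chroman-3-ol, via flavan-3,4-diol 3 (not isolated)
Conditions: NaBH4, THF/EtOH, 0 °C; aq. work-up; then 2-ethoxyethanol, CSA (cat.), CH2Cl2, rt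
Reagents that add atoms: 2-ethoxyethanol, CCOCCO
Why: Borohydride reduction of the aryl ketone gives the 2,3-trans-3,4-trans diol, and only its benzylic 4-OH (para-activated by the 7-benzyloxy group) ionises under mild acid and is trapped by the alcohol (SN1 etherification), which keeps the native C4 oxygen as the later leaving group; the C4 configuration is of no consequence because C4 is re-ionised in step 5.

Step 3
Reactants: 4
Product: 5 (2R,4R)-7-(benzyloxy)-4-(2-ethoxyethoxy)-2-[3,4,5-tris(benzyloxy)phenyl]chroman-3-one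
Conditions: Dess–Martin periodinane, CH2Cl2, rt
Reagents that add atoms: none
Why: Dess–Martin oxidation of the only free (secondary) alcohol under near-neutral conditions, as in the catechin-to-epicatechin tactic, avoids enolisation of the benzylic C2 centre.

Step 4
Reactants: 5
Product: 6 (2R,3R,4R)-7-(benzyloxy)-4-(2-ethoxyethoxy)-2-[3,4,5-tris(benzyloxy)phenyl]chroman-3-ol (2,3-cis)
Conditions: LiBH(s-Bu)3, THF, −78 °C
Reagents that add atoms: none
Why: Diastereoselective ketone reduction in which the bulky hydride attacks the β-face, anti to the 2α-aryl and 4α-alkoxy groups, should give the axial 3α-alcohol (2,3-cis), the known outcome for flavan-3-ones.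

Step 5
Reactants: 6; 7 cyclohexane-1,3-dione
Product: 8 2-[(2R,3R,4R)-7-(benzyloxy)-3-hydroxy-2-[3,4,5-tris(benzyloxy)phenyl]chroman-4-yl]-3-hydroxycyclohex-2-en-1-one (4β, 3,4-trans)
Conditions: 7 (5 equiv), BF3·OEt2, CH2Cl2, −20 → 0 °C
Reagents that add atoms: none
Why: Lewis-acid ionisation of the 4-alkoxy group gives the 7-benzyloxy-stabilised benzylic C4 cation, which is captured at C2 of the strongly nucleophilic enol of 7 (in excess, to outrun Friedel–Crafts self-condensation through ring A) anti to the axial 3α-OH, giving the 3,4-trans product as is usual for 2,3-cis flavan C4 cations.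

Step 6
Reactants: 8
Product: 9 3-(benzyloxy)-2-[(2R,3R,4R)-3,7-bis(benzyloxy)-2-[3,4,5-tris(benzyloxy)phenyl]chroman-4-yl]cyclohex-2-en-1-one
Conditions: NaH, BnBr, Bu4NI (cat.), DMF, 0 °C → rt
Reagents that add atoms: benzyl bromide, BrCc1ccccc1
Why: Double Williamson alkylation in which the alkoxide and the 1,3-dione enolate both react at oxygen (C-alkylation at the fully flanked C2 is sterically blocked), giving the vinylogous benzyl ester that differentiates the two oxygens of the future ring D.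

Step 7
Reactants: 9
Product: 10 3-(benzyloxy)-2-[(2R,3R,4R)-3,7-bis(benzyloxy)-2-[3,4,5-tris(benzyloxy)phenyl]chroman-4-yl]-6-(hydroxymethylidene)cyclohex-2-en-1-one
Conditions: LiN(i-Pr)2 (2.2 equiv), THF, −78 °C; HCO2Et, −78 → 0 °C
Reagents that add atoms: ethyl formate, CCOC=O
Why: Kinetic α'-deprotonation of the 3-alkoxy-enone (Stork–Danheiser regiochemistry) followed by Claisen formylation installs the one carbon that becomes C4 of ring F.

Step 8
Reactants: 10
Product: 11 4-(benzyloxy)-3-[(2R,3R,4R)-3,7-bis(benzyloxy)-2-[3,4,5-tris(benzyloxy)phenyl]chroman-4-yl]-2-hydroxybenzaldehyde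
Conditions: DDQ (1.1 equiv), 1,4-dioxane, rt, short reaction time
Reagents that add atoms: none
Why: DDQ dehydrogenation of a 2-(hydroxymethylene) ketone, one of the fastest DDQ oxidations, gives the cross-conjugated dienone, which should tautomerise at once to the hydrogen-bonded salicylaldehyde, aromatisation of ring D being the driving force.

Step 9
Reactants: 12 (−)-epicatechin, (2R,3R)-2-(3,4-dihydroxyphenyl)chroman-3,5,7-triol
Product: 13 (2R,3R)-5,7-bis(benzyloxy)-2-[3,4-bis(benzyloxy)phenyl]chroman-3-ol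
Conditions: BnBr, K2CO3, DMF, N2, rt
Reagents that add atoms: benzyl bromide, BrCc1ccccc1
Why: Williamson etherification of the four phenols with K2CO3 leaves the secondary 3-OH and both stereocentres untouched.

Step 10
Reactants: 13
Product: 14 (2R,3R)-5,7-bis(benzyloxy)-2-[3,4-bis(benzyloxy)phenyl]-8-bromochroman-3-ol
Conditions: NBS (1.0 equiv), CH2Cl2, −78 °C → rt
Reagents that add atoms: N-bromosuccinimide, O=C1CCC(=O)N1Br
Why: Electrophilic aromatic bromination that is known to be selective for C8 of 5,7-di-O-benzyl flavan-3-ols installs the handle for metalation of ring G.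

Step 11
Reactants: 14
Product: 15 (2R,3R)-3,5,7-tris(benzyloxy)-2-[3,4-bis(benzyloxy)phenyl]-8-bromochroman
Conditions: NaH, BnBr, DMF, 0 °C → rt
Reagents that add atoms: benzyl bromide, BrCc1ccccc1
Why: Williamson benzylation of the remaining secondary alcohol ensures that no acidic proton interferes with the halogen–lithium exchange.

Step 12
Reactants: 16 3,4,5-tris(benzyloxy)benzaldehyde
Product: 17 1,2,3-tris(benzyloxy)-5-ethynylbenzene
Conditions: dimethyl (1-diazo-2-oxopropyl)phosphonate, K2CO3, MeOH/THF, rt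
Reagents that add atoms: Ohira–Bestmann reagent, COP(=O)(OC)C(=[N+]=[N-])C(C)=O
Why: Seyferth–Gilbert homologation in its Ohira–Bestmann form converts the aldehyde into the terminal alkyne under mild base that the benzyl ethers tolerate.

Step 13
Reactants: 17
Product: 18 benzyl(dimethyl){(Z)-2-[3,4,5-tris(benzyloxy)phenyl]ethenyl}silane
Conditions: BnMe2SiH, [RuCl2(p-cymene)]2 (cat.), CH2Cl2, 40 °C
Reagents that add atoms: benzyldimethylsilane, C[SiH](C)Cc1ccccc1
Why: Trans-hydrosilylation of a terminal arylacetylene with the divalent ruthenium arene chloride dimer is known to give the β-(Z)-vinylsilane by anti addition of Si–H, which sets the alkene geometry that becomes the C2/C3 cis relationship.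

Step 14
Reactants: 15; 11
Product: 20 {4-(benzyloxy)-3-[(2R,3R,4R)-3,7-bis(benzyloxy)-2-[3,4,5-tris(benzyloxy)phenyl]chroman-4-yl]-2-hydroxyphenyl}{(2R,3R)-3,5,7-tris(benzyloxy)-2-[3,4-bis(benzyloxy)phenyl]chroman-8-yl}methanol (both carbinol epimers), via 8-lithio flavan 19 (not isolated)
Conditions: 15, t-BuLi (2 equiv), THF, −78 °C; then 11 (pre-treated with NaH, THF, 0 °C), −78 → −20 °C; H2O
Reagents that add atoms: none
Why: Bromine–lithium exchange gives the 8-lithio flavan, a species known to add to carbonyl groups, and the pre-formed sodium phenoxide of 11 keeps the aldehyde available for 1,2-addition; both carbinol epimers converge on the same quinone methide, so the new centre needs no control.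

Step 15
Reactants: 20; 18
Product: 22 cycloadduct, the tetradeca-O-benzyl trimer carrying benzyldimethylsilyl in place of the ring F 3-hydroxyl (ring F 2α-aryl, 3α-silyl, 4α-aryl, all-cis), via o-quinone methide 21 (not isolated)
Conditions: TRIP [3,3'-bis(2,4,6-triisopropylphenyl)-1,1'-binaphthyl-2,2'-diyl hydrogen phosphate] (10 mol %, the enantiomer that delivers the drawn ring F configuration), 5 Å molecular sieves, toluene, 40 °C; 20 added slowly to 18 (5 equiv)
Reagents that add atoms: none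
Why: Proposed new method: the chiral phosphoric acid ionises the carbinol of 20 to the hydrogen-bonded (E)-o-quinone methide 21 (O1=C8a–C4a=C4 of ring D), which reacts with the (Z)-vinylsilane 18 in an inverse-electron-demand oxa-[4+2] cycloaddition, C4–C3 bond formation running ahead of O1–C2 closure. The closest known reaction is the Brønsted-acid-catalysed hetero-Diels–Alder reaction of o-quinone methides from o-hydroxybenzhydrols with styrenes to give 2,4-cis-flavans; new is the β-silylstyrene as a masked enol, whose regiochemistry is doubly secured because attack at the silicon-bearing carbon places the developing cation at a carbon that is benzylic to ring E and β to silicon. Ring F is closed by the cycloaddition itself (in the stepwise limit a six-membered closure of the ring D oxygen onto the C2 benzylic cation). C2/C3 cis follows from the retained Z geometry of 18, and C3/C4 and C2/C4 cis from the endo transition state in which ring E lies under the quinone methide while the E-configured methide keeps ring G outside, so the all-cis triad is the suprafacial endo product. The absolute sense requires bond formation on the Re face of the methide carbon C4, which the chiral phosphate is meant to enforce, the neighbouring C4 stereocentre of ring C ortho to O1 being a second control element. The step needs endo over exo selectivity and cycloaddition over protodesilylation or Friedel–Crafts capture by the alkoxyarene rings of a second molecule; the weak acid, the fast intramolecular O-capture, the excess of 18 with slow addition of 20 and the steric shielding of the di-ortho-substituted diarylmethyl centre are relied on for this.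

Step 16
Reactants: 22
Product: 23 tetradeca-O-benzyl ether of the target with free 3α-OH on ring F (ring F 2R,3R,4S)
Conditions: Bu4NF, THF, 0 °C; then 30% H2O2, KHCO3, MeOH/THF, 40 °C
Reagents that add atoms: hydrogen peroxide, OO
Why: Tamao–Fleming oxidation of the benzyldimethylsilyl group, in which fluoride cleaves the Si–benzyl bond and peroxide-induced 1,2-migration of C3 from silicon to oxygen proceeds with retention, should give the axial 3α-OH, while the axial C–Si bond is gauche to the C2–O1 bond so that anti β-elimination is stereoelectronically disfavoured.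

Step 17
Reactants: 23
Product: 24 target, epirobinetinidol-(4β→8)-epirobinetinidol-(4α→8)-epicatechin (upper unit 2R,3R,4R; middle unit 2R,3R,4S; lower unit 2R,3R)
Conditions: H2 (1 atm), Pd(OH)2/C, THF/MeOH/H2O, rt
Reagents that add atoms: none
Why: Global hydrogenolysis of the fourteen benzyl ethers under neutral conditions, which leave the acid-sensitive interflavan bonds and the benzylic C2–O bonds intact, releases the target.

## Compound list

1 | (+)-dihydrorobinetin | Oc1ccc2c(c1)O[C@H](c1cc(O)c(O)c(O)c1)[C@@H](O)C2=O | starting material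
2 | (2R,3R)-7-(benzyloxy)-3-hydroxy-2-[3,4,5-tris(benzyloxy)phenyl]chroman-4-one | O(Cc1ccccc1)c1ccc2c(c1)O[C@H](c1cc(OCc3ccccc3)c(OCc3ccccc3)c(OCc3ccccc3)c1)[C@@H](O)C2=O | intermediate
3 | (2R,3S,4R)-7-(benzyloxy)-2-[3,4,5-tris(benzyloxy)phenyl]chroman-3,4-diol | O(Cc1ccccc1)c1ccc2c(c1)O[C@H](c1cc(OCc3ccccc3)c(OCc3ccccc3)c(OCc3ccccc3)c1)[C@@H](O)[C@@H]2O | intermediate
4 | (2R,3S,4R)-7-(benzyloxy)-4-(2-ethoxyethoxy)-2-[3,4,5-tris(benzyloxy)phenyl]chroman-3-ol | O(Cc1ccccc1)c1ccc2c(c1)O[C@H](c1cc(OCc3ccccc3)c(OCc3ccccc3)c(OCc3ccccc3)c1)[C@@H](O)[C@@H]2OCCOCC | intermediate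
5 | (2R,4R)-7-(benzyloxy)-4-(2-ethoxyethoxy)-2-[3,4,5-tris(benzyloxy)phenyl]chroman-3-one | O(Cc1ccccc1)c1ccc2c(c1)O[C@H](c1cc(OCc3ccccc3)c(OCc3ccccc3)c(OCc3ccccc3)c1)C(=O)[C@@H]2OCCOCC | intermediate
6 | (2R,3R,4R)-7-(benzyloxy)-4-(2-ethoxyethoxy)-2-[3,4,5-tris(benzyloxy)phenyl]chroman-3-ol | O(Cc1ccccc1)c1ccc2c(c1)O[C@H](c1cc(OCc3ccccc3)c(OCc3ccccc3)c(OCc3ccccc3)c1)[C@H](O)[C@@H]2OCCOCC | intermediate
7 | cyclohexane-1,3-dione | O=C1CCCC(=O)C1 | starting material
8 | 2-[(2R,3R,4R)-7-(benzyloxy)-3-hydroxy-2-[3,4,5-tris(benzyloxy)phenyl]chroman-4-yl]-3-hydroxycyclohex-2-en-1-one | O(Cc1ccccc1)c1ccc2c(c1)O[C@H](c1cc(OCc3ccccc3)c(OCc3ccccc3)c(OCc3ccccc3)c1)[C@H](O)[C@H]2C1=C(O)CCCC1=O | intermediate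
9 | 3-(benzyloxy)-2-[(2R,3R,4R)-3,7-bis(benzyloxy)-2-[3,4,5-tris(benzyloxy)phenyl]chroman-4-yl]cyclohex-2-en-1-one | O(Cc1ccccc1)c1ccc2c(c1)O[C@H](c1cc(OCc3ccccc3)c(OCc3ccccc3)c(OCc3ccccc3)c1)[C@H](OCc1ccccc1)[C@H]2C1=C(OCc3ccccc3)CCCC1=O | intermediate
10 | 6-(hydroxymethylidene) derivative of 9 | O(Cc1ccccc1)c1ccc2c(c1)O[C@H](c1cc(OCc3ccccc3)c(OCc3ccccc3)c(OCc3ccccc3)c1)[C@H](OCc1ccccc1)[C@H]2C1=C(OCc3ccccc3)CCC(=CO)C1=O | intermediate
11 | 4-(benzyloxy)-3-[(2R,3R,4R)-3,7-bis(benzyloxy)-2-[3,4,5-tris(benzyloxy)phenyl]chroman-4-yl]-2-hydroxybenzaldehyde | O(Cc1ccccc1)c1ccc2c(c1)O[C@H](c1cc(OCc3ccccc3)c(OCc3ccccc3)c(OCc3ccccc3)c1)[C@H](OCc1ccccc1)[C@H]2c1c(O)c(C=O)ccc1OCc1ccccc1 | intermediate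
12 | (−)-epicatechin | Oc1cc(O)c2c(c1)O[C@H](c1ccc(O)c(O)c1)[C@H](O)C2 | starting material
13 | (2R,3R)-5,7-bis(benzyloxy)-2-[3,4-bis(benzyloxy)phenyl]chroman-3-ol | O(Cc1ccccc1)c1cc(OCc3ccccc3)c2c(c1)O[C@H](c1ccc(OCc3ccccc3)c(OCc3ccccc3)c1)[C@H](O)C2 | intermediate
14 | (2R,3R)-5,7-bis(benzyloxy)-2-[3,4-bis(benzyloxy)phenyl]-8-bromochroman-3-ol | O(Cc1ccccc1)c1cc(OCc3ccccc3)c2c(c1Br)O[C@H](c1ccc(OCc3ccccc3)c(OCc3ccccc3)c1)[C@H](O)C2 | intermediate
15 | (2R,3R)-3,5,7-tris(benzyloxy)-2-[3,4-bis(benzyloxy)phenyl]-8-bromochroman | O(Cc1ccccc1)c1cc(OCc3ccccc3)c2c(c1Br)O[C@H](c1ccc(OCc3ccccc3)c(OCc3ccccc3)c1)[C@H](OCc1ccccc1)C2 | intermediate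
16 | 3,4,5-tris(benzyloxy)benzaldehyde | O=Cc1cc(OCc2ccccc2)c(OCc2ccccc2)c(OCc2ccccc2)c1 | starting material
17 | 1,2,3-tris(benzyloxy)-5-ethynylbenzene | C#Cc1cc(OCc2ccccc2)c(OCc2ccccc2)c(OCc2ccccc2)c1 | intermediate
18 | benzyl(dimethyl){(Z)-2-[3,4,5-tris(benzyloxy)phenyl]ethenyl}silane | C[Si](C)(Cc1ccccc1)/C=C\c1cc(OCc2ccccc2)c(OCc2ccccc2)c(OCc2ccccc2)c1 | intermediate
19 | (2R,3R)-3,5,7-tris(benzyloxy)-2-[3,4-bis(benzyloxy)phenyl]chroman-8-yllithium | O(Cc1ccccc1)c1cc(OCc3ccccc3)c2c(c1[Li])O[C@H](c1ccc(OCc3ccccc3)c(OCc3ccccc3)c1)[C@H](OCc1ccccc1)C2 | intermediate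
20 | o-hydroxybenzhydrol linking ring D (with the upper unit at its C8) to C8 of ring G, both carbinol epimers | O(Cc1ccccc1)c1ccc2c(c1)O[C@H](c1cc(OCc3ccccc3)c(OCc3ccccc3)c(OCc3ccccc3)c1)[C@H](OCc1ccccc1)[C@H]2c1c(O)c(C(O)c3c(OCc4ccccc4)cc(OCc4ccccc4)c4c3O[C@H](c3ccc(OCc5ccccc5)c(OCc5ccccc5)c3)[C@H](OCc3ccccc3)C4)ccc1OCc1ccccc1 | intermediate
21 | (E)-o-quinone methide of ring D, methide carbon bearing ring G | O(Cc1ccccc1)c1ccc2c(c1)O[C@H](c1cc(OCc3ccccc3)c(OCc3ccccc3)c(OCc3ccccc3)c1)[C@H](OCc1ccccc1)[C@H]2C1=C(OCc3ccccc3)C=C/C(=C\c3c(OCc4ccccc4)cc(OCc4ccccc4)c4c3O[C@H](c3ccc(OCc5ccccc5)c(OCc5ccccc5)c3)[C@H](OCc3ccccc3)C4)C1=O | intermediate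
22 | cycloadduct, tetradeca-O-benzyl trimer with 3α-benzyldimethylsilyl on ring F (ring F all-cis) | O(Cc1ccccc1)c1ccc2c(c1)O[C@H](c1cc(OCc3ccccc3)c(OCc3ccccc3)c(OCc3ccccc3)c1)[C@H](OCc1ccccc1)[C@H]2c1c(OCc3ccccc3)ccc2c1O[C@H](c1cc(OCc3ccccc3)c(OCc3ccccc3)c(OCc3ccccc3)c1)[C@H]([Si](C)(C)Cc1ccccc1)[C@@H]2c1c(OCc3ccccc3)cc(OCc3ccccc3)c2c1O[C@H](c1ccc(OCc3ccccc3)c(OCc3ccccc3)c1)[C@H](OCc1ccccc1)C2 | intermediate
23 | tetradeca-O-benzyl ether of the target, free 3-OH on ring F | O(Cc1ccccc1)c1ccc2c(c1)O[C@H](c1cc(OCc3ccccc3)c(OCc3ccccc3)c(OCc3ccccc3)c1)[C@H](OCc1ccccc1)[C@H]2c1c(OCc3ccccc3)ccc2c1O[C@H](c1cc(OCc3ccccc3)c(OCc3ccccc3)c(OCc3ccccc3)c1)[C@H](O)[C@@H]2c1c(OCc3ccccc3)cc(OCc3ccccc3)c2c1O[C@H](c1ccc(OCc3ccccc3)c(OCc3ccccc3)c1)[C@H](OCc1ccccc1)C2 | intermediate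
24 | target, epirobinetinidol-(4β→8)-epirobinetinidol-(4α→8)-epicatechin | Oc1ccc2c(c1)O[C@H](c1cc(O)c(O)c(O)c1)[C@H](O)[C@H]2c1c(O)ccc2c1O[C@H](c1cc(O)c(O)c(O)c1)[C@H](O)[C@@H]2c1c(O)cc(O)c2c1O[C@H](c1ccc(O)c(O)c1)[C@H](O)C2 | target

## Step count and risks

Total step count: 17. Longest linear sequence: 12 steps (steps 1–8, then 14–17).

**Step 15 (Proposed new method).**
- What may go wrong: the twisted cis-disubstituted vinylsilane may add too slowly to the heavily stabilised quinone methide, so that Friedel–Crafts oligomerisation takes over. The cis-silyl group may erode the endo preference or the facial bias. Ipso-attack may end in loss of silicon.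
- Fallback (known reaction types): it sets out from 20 and alkyne 17 and comes back at 23.
- Rhodium-catalysed trans-hydroboration of 17 with catecholborane ([Rh(cod)Cl]2, P(i-Pr)3, Et3N) would give the (Z)-alkenyl catechol boronate F1, which is hydrolysed to the (Z)-alkenylboronic acid F2.
- Chiral-diol- or phosphoric-acid-catalysed 1,4-addition of F2 to the quinone methide generated from 20 (boronate conjugate addition to o-quinone methides, alkene geometry retained, C4 of ring F set by the catalyst) would give the (Z)-1,1,3-triarylpropene F3 with the ring D phenol free.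
- Asymmetric epoxidation of the cis-olefin with a chiral dioxirane (Shi epoxidation, KHSO5) would give the cis-epoxide F4.
- Acid-catalysed (CSA) 6-endo opening of F4 by the ring D phenol at the benzylic carbon, with inversion, would form O1–C2 and give 23 directly with the 2,3-cis arrangement.

**Step 16.**
- What may go wrong: fluoride activation of the hindered axial silane may trigger β-elimination of the ring F aryloxy group (ring opening), or the crowded silicon may resist peroxide attack. Anti-elimination would give the (Z)-alkene F3, which can still be taken on through epoxide F4 as above.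
- Fallback: it sets out from 17 and 20 and comes back at 23.
- Hydrosilylation of 17 with isopropoxydimethylsilane under the conditions of step 13 would give the (Z)-alkenyl(isopropoxy)dimethylsilane F5.
- The cycloaddition of step 15 with 20 would give the alkoxysilyl cycloadduct F6.
- The heteroatom-activated silicon of F6 would be oxidised by H2O2/KHCO3 without any fluoride, with retention, to 23.

**Step 8.**
- What may go wrong: DDQ may also abstract hydride from the doubly activated C4–H of ring C or from benzylic ether positions, or over-oxidise the electron-rich product.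
- Fallback: it sets out from 9 and comes back at 11.
- LiN(i-Pr)2 then PhSeBr would give the α'-phenylselenide F7.
- Oxidation (H2O2, pyridine) and selenoxide syn-elimination would give a dienone that tautomerises to the phenol F8.
- Ortho-selective formylation of F8 (MgCl2, Et3N, paraformaldehyde, MeCN, reflux; Casnati–Skattebøl conditions) would give 11, the only free ortho position being the required one.

## Further compounds

F1 | step 15 | 2-{(Z)-2-[3,4,5-tris(benzyloxy)phenyl]ethenyl}-1,3,2-benzodioxaborole | c1ccc2OB(/C=C\c3cc(OCc4ccccc4)c(OCc4ccccc4)c(OCc4ccccc4)c3)Oc2c1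
F2 | step 15 | {(Z)-2-[3,4,5-tris(benzyloxy)phenyl]ethenyl}boronic acid | OB(O)/C=C\c1cc(OCc2ccccc2)c(OCc2ccccc2)c(OCc2ccccc2)c1
F3 | step 15 | (Z)-1,1,3-triarylpropene, ring D phenol bearing the CH(ring G)–CH=CH–(ring E) chain, C4 configured as in 23 | O(Cc1ccccc1)c1ccc2c(c1)O[C@H](c1cc(OCc3ccccc3)c(OCc3ccccc3)c(OCc3ccccc3)c1)[C@H](OCc1ccccc1)[C@H]2c1c(O)c([C@H](/C=C\c3cc(OCc4ccccc4)c(OCc4ccccc4)c(OCc4ccccc4)c3)c3c(OCc4ccccc4)cc(OCc4ccccc4)c4c3O[C@H](c3ccc(OCc5ccccc5)c(OCc5ccccc5)c3)[C@H](OCc3ccccc3)C4)ccc1OCc1ccccc1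
F4 | step 15 | cis-epoxide of F3 (epoxide carbons are the future C2 and C3 of ring F) | O(Cc1ccccc1)c1ccc2c(c1)O[C@H](c1cc(OCc3ccccc3)c(OCc3ccccc3)c(OCc3ccccc3)c1)[C@H](OCc1ccccc1)[C@H]2c1c(O)c([C@H]([C@H]3O[C@H]3c3cc(OCc4ccccc4)c(OCc4ccccc4)c(OCc4ccccc4)c3)c3c(OCc4ccccc4)cc(OCc4ccccc4)c4c3O[C@H](c3ccc(OCc5ccccc5)c(OCc5ccccc5)c3)[C@H](OCc3ccccc3)C4)ccc1OCc1ccccc1
F5 | step 16 | dimethyl(propan-2-yloxy){(Z)-2-[3,4,5-tris(benzyloxy)phenyl]ethenyl}silane | CC(C)O[Si](C)(C)/C=C\c1cc(OCc2ccccc2)c(OCc2ccccc2)c(OCc2ccccc2)c1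
F6 | step 16 | analogue of 22 with isopropoxydimethylsilyl at C3 of ring F | O(Cc1ccccc1)c1ccc2c(c1)O[C@H](c1cc(OCc3ccccc3)c(OCc3ccccc3)c(OCc3ccccc3)c1)[C@H](OCc1ccccc1)[C@H]2c1c(OCc3ccccc3)ccc2c1O[C@H](c1cc(OCc3ccccc3)c(OCc3ccccc3)c(OCc3ccccc3)c1)[C@H]([Si](C)(C)OC(C)C)[C@@H]2c1c(OCc3ccccc3)cc(OCc3ccccc3)c2c1O[C@H](c1ccc(OCc3ccccc3)c(OCc3ccccc3)c1)[C@H](OCc1ccccc1)C2
F7 | step 8 | 6-(phenylselanyl) derivative of 9 | O(Cc1ccccc1)c1ccc2c(c1)O[C@H](c1cc(OCc3ccccc3)c(OCc3ccccc3)c(OCc3ccccc3)c1)[C@H](OCc1ccccc1)[C@H]2C1=C(OCc3ccccc3)CCC([Se]c3ccccc3)C1=O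
F8 | step 8 | 3-(benzyloxy)-2-[(2R,3R,4R)-3,7-bis(benzyloxy)-2-[3,4,5-tris(benzyloxy)phenyl]chroman-4-yl]phenol | O(Cc1ccccc1)c1ccc2c(c1)O[C@H](c1cc(OCc3ccccc3)c(OCc3ccccc3)c(OCc3ccccc3)c1)[C@H](OCc1ccccc1)[C@H]2c1c(O)cccc1OCc1ccccc1
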